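The route rests on cutting the C3a′–C3′ bond of ring D, the second butylidene-butenolide: the σ-bond that joins the bicyclo[2.2.2]octene carbon C3a′ to the enol-ester carbon C3′. The precursor is a β-bromoacrylate (bromine on C3a′) whose C7a′ carboxyl carries an (E)-pent-1-enyl ester. One cationic 5-exo Mizoroki–Heck cyclisation forms C3a′–C3′ and, by loss of H3′, the (Z)-butylidene, exploiting that C3′ is an acyloxy-substituted alkene carbon tethered through C1′–O2′. The carbocyclic rings B and C come from a double Michael union of a chiral 4-silyloxycyclohexenone with cyclohexenone; ring A is closed by carbonylative enol-lactonisation.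

Key step: step 12

Assumption: enone 1 is taken as a catalogue compound in enantiopure (S) form; 2, 6 and 17 are commodity chemicals.

Locants: unit one is lactone ring A (C1, O2, C3, exocyclic C8) fused to cyclohexene ring B (C3a, C4, C5, C6, C7, C7a). Unit two carries primes: ring C is the bicyclo[2.2.2]octane (bridgeheads C4′ and C7′; bridges C3a′–C7a′, C5′–C6′ and C7–C6) and ring D is the lactone (C1′, O2′, C3′, exocyclic C8′). All tricyclic compounds have the absolute configuration shown in their SMILES.

Step 1
Reactants: 1 (S)-4-(tert-butyldimethylsilyloxy)cyclohex-2-en-1-one; 2 cyclohex-2-en-1-one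
Product: 5 tricyclic 7a-ketone with C6′ silyl enol ether, via lithium dienolate 3 (not isolated), via tricyclic lithium enolate 4 (not isolated)
Conditions: LiN(i-Pr)2, THF, −78 °C; 2, −78 → −20 °C; t-BuMe2SiOTf, −78 °C
Reagents that add atoms: tert-butyldimethylsilyl trifluoromethanesulfonate, CC(C)(C)[Si](C)(C)OS(=O)(=O)C(F)(F)F
Why: Kinetic α′-deprotonation gives cross-conjugated dienolate 3, whose anionic double Michael addition (formal endo Diels–Alder) to 2 forms C7′–C6 and then C7–C4′ anti to the C3a′ silyloxy group, with ring B cis-fused and syn to the enolate bridge, so C4′, C7′, C6 and C7 are all set by the C3a′ stereocentre; trapping the regiodefined C5′=C6′ enolate 4 as its silyl enol ether differentiates the two carbonyl groups.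

Step 2
Reactants: 5 tricyclic 7a-ketone with C6′ silyl enol ether; 6 pentanoyl chloride
Product: 7 3a-pentanoyl β-diketone (drawn as its C7a enol)
Conditions: LiN(SiMe3)2 (2.2 equiv), toluene–THF, −78 → 0 °C; then 6; aq. NH4Cl
Reagents that add atoms: none
Why: Claisen-type C-acylation of the less hindered C3a lithium enolate of the ring B ketone (C6′ is masked as the silyl enol ether) should give the β-diketone, which the second equivalent of base removes as its diketonate; no lasting stereocentre is created.

Step 3
Reactants: 7 3a-pentanoyl β-diketone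
Product: 8 β-acyl vinyl triflate (triflate on C7a)
Conditions: NaH, PhNTf2, THF, 0 °C → rt
Reagents that add atoms: N-phenylbis(trifluoromethanesulfonimide), FC(F)(F)S(=O)(=O)N(c1ccccc1)S(=O)(=O)C(F)(F)F
Why: Enol triflate formation by O-sulfonylation of the sodium β-diketonate is expected at the ring oxygen on C7a, giving the endocyclic C7a=C3a vinyl triflate conjugated with the side-chain ketone, as is usual for 2-acylcycloalkanones.

Step 4
Reactants: 8 β-acyl vinyl triflate
Product: 9 ring A butylidene lactone with C6′ silyl enol ether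
Conditions: Pd(PPh3)4 (5 mol %), CO (1 atm), Et3N, MeCN, 60 °C
Reagents that add atoms: carbon monoxide, [C-]#[O+]
Why: Carbonylative enol-lactonisation of a β-acyl vinyl triflate: oxidative addition, CO insertion at C7a and capture of the acylpalladium by the enol oxygen of the butyl ketone should close ring A with the thermodynamically preferred (Z)-butylidene geometry.

Step 5
Reactants: 9 ring A butylidene lactone with C6′ silyl enol ether
Product: 11 C6′ alcohol, via C6′ ketone 10 (not isolated)
Conditions: Bu4NF, AcOH, THF, −20 °C; then MeOH, CeCl3·7H2O, NaBH4, −78 °C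
Reagents that add atoms: none
Why: Buffered fluoride should cleave the enol silyl ether much faster than the secondary alkyl silyl ether, and Luche reduction of ketone 10 should deliver hydride from the open face next to C7a′H2 (the other face is blocked by C5H2 of ring B), placing the C6′ hydroxyl syn to the C6–C7 bridge (6′R) without touching the enol lactone.

Step 6
Reactants: 11 C6′ alcohol
Product: 12 C6′ triisopropylsilyl ether
Conditions: i-Pr3SiOTf, 2,6-lutidine, CH2Cl2, 0 °C → rt
Reagents that add atoms: triisopropylsilyl trifluoromethanesulfonate, CC(C)[Si](OS(=O)(=O)C(F)(F)F)(C(C)C)C(C)C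
Why: Silyl ether formation with the silyl triflate should protect the hindered secondary alcohol as a robust ether that is orthogonal to the C3a′ tert-butyldimethylsilyl ether.

Step 7
Reactants: 12 C6′ triisopropylsilyl ether
Product: 13 C3a′ alcohol
Conditions: HF·pyridine, pyridine, THF, 0 °C → rt
Reagents that add atoms: none
Why: Selective acidic fluoride desilylation, because a secondary tert-butyldimethylsilyl ether is cleaved much faster than the hindered triisopropylsilyl ether and the enol lactone tolerates these conditions.

Step 8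
Reactants: 13 C3a′ alcohol
Product: 14 C3a′ ketone
Conditions: Dess–Martin periodinane, NaHCO3, CH2Cl2, rt
Reagents that add atoms: none
Why: Dess–Martin oxidation under buffered, non-basic conditions should give the ketone, whose only enolisable position is C7a′ because C4′ is a bridgehead.

Step 9
Reactants: 14 C3a′ ketone
Product: 15 β-bromo enal (Br on C3a′, CHO on C7a′)
Conditions: PBr3, DMF, CHCl3, 0 → 60 °C; then aq. NaOAc
Reagents that add atoms: N,N-dimethylformamide, CN(C)C=O; phosphorus tribromide, BrP(Br)Br; water, O
Why: Vilsmeier–Haack–Arnold bromoformylation: the enol is formylated at C7a′ by the bromoiminium salt and the carbonyl oxygen is exchanged for bromide, so the halide sits on C3a′ and the future C1′ on C7a′ with no regiochemical choice.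

Step 10
Reactants: 15 β-bromo enal
Product: 16 β-bromo acrylic acid
Conditions: NaClO2, NaH2PO4, 2-methylbut-2-ene, t-BuOH–H2O, rt
Reagents that add atoms: sodium chlorite, [Na+].[O-]Cl=O
Why: Pinnick oxidation should convert the enal into the acid without affecting the vinyl bromide or the enol lactone, the hypochlorite being scavenged by the alkene additive.

Step 11
Reactants: 16 β-bromo acrylic acid; 17 (E)-pent-1-en-1-ylboronic acid
Product: 18 (E)-pent-1-enyl ester
Conditions: Cu(OAc)2 (20 mol %), DMAP, 4 Å MS, O2 (1 atm), CH2Cl2, rt → 40 °C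
Reagents that add atoms: none
Why: Chan–Lam-type copper-catalysed oxidative O-alkenylation of the carboxylic acid should proceed with retention of the (E) geometry and install the enol ester that tethers C3′ to C7a′.

Step 12
Reactants: 18 (E)-pent-1-enyl ester
Product: 19 6′-O-triisopropylsilyl ether of the target
Conditions: Pd(OAc)2 (10 mol %), dppp (12 mol %), Ag2CO3, MeCN, 80 °C
Reagents that add atoms: none
Why: Oxidative addition of zerovalent palladium into the C3a′–Br bond and bromide abstraction by silver give a cationic alkenylpalladium species that inserts the enol-ester alkene with C3a′ bonding to the oxygen-bearing carbon C3′ and palladium going to C8′; syn β-hydride elimination of H3′ then releases the C7a′=C3a′–C3′=C8′ diene of ring D. The closest known reaction type is the intramolecular Mizoroki–Heck cyclisation of alkenyl or aryl halides onto enol ethers and enamides to give alkylidene heterocycles, together with the α-arylation of vinyl esters under cationic palladium. Ring D is closed in the 5-exo-trig mode. No stereocentre is formed; the (Z) geometry of the butylidene follows from stereospecific syn insertion and syn β-hydride elimination on the (E)-enol ester and is also the thermodynamically preferred one. The step needs 5-exo over 6-endo insertion and β-hydride over β-acyloxy elimination: the short C7a′–C1′–O2′ tether and the electronic preference of cationic palladium for the oxygen-bearing carbon should secure the former, and the halide-free cationic manifold together with the allylic, oxygen-activated C3′–H bond should favour the latter.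

Step 13
Reactants: 19 6′-O-triisopropylsilyl ether of the target
Product: 20 target CNP0289078.2
Conditions: HF·pyridine, THF, 0 °C → rt
Reagents that add atoms: none
Why: Acidic fluoride desilylation should free the C6′ hydroxyl while leaving both base-sensitive enol lactones intact.

Compound list
1 | (S)-4-(tert-butyldimethylsilyloxy)cyclohex-2-en-1-one | O=C1C=C[C@@H](O[Si](C)(C)C(C)(C)C)CC1 | starting material
2 | cyclohex-2-en-1-one | O=C1C=CCCC1 | starting material
3 | lithium (S)-4-(tert-butyldimethylsilyloxy)cyclohexa-1,5-dien-1-olate (cross-conjugated dienolate of 1) | [Li]OC1=CC[C@H](O[Si](C)(C)C(C)(C)C)C=C1 | intermediate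
4 | tricyclic lithium enolate (C5′=C6′–OLi) of the double Michael adduct; ring B 7a-ketone, 3a′-silyloxy | O=C2CCC[C@@H]1[C@H]3C[C@H](O[Si](C)(C)C(C)(C)C)[C@H](C=C3O[Li])[C@H]21 | intermediate
5 | tricyclic 7a-ketone: ring B cis-fused at C6–C7 and syn to the C5′=C6′ bridge, C6′ tert-butyldimethylsilyl enol ether, 3a′-tert-butyldimethylsilyloxy anti to the C6–C7 bridge | O=C2CCC[C@@H]1[C@H]3C[C@H](O[Si](C)(C)C(C)(C)C)[C@H](C=C3O[Si](C)(C)C(C)(C)C)[C@H]21 | intermediate
6 | pentanoyl chloride | CCCCC(Cl)=O | starting material
7 | 3a-pentanoyl derivative of 5 (β-diketone, drawn as the C7a enol) | OC2=C(C(=O)CCCC)CC[C@@H]1[C@H]3C[C@H](O[Si](C)(C)C(C)(C)C)[C@H](C=C3O[Si](C)(C)C(C)(C)C)[C@H]21 | intermediate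
8 | C7a=C3a vinyl triflate: 7a-trifluoromethanesulfonyloxy, 3a-pentanoyl | FC(F)(F)S(=O)(=O)OC2=C(C(=O)CCCC)CC[C@@H]1[C@H]3C[C@H](O[Si](C)(C)C(C)(C)C)[C@H](C=C3O[Si](C)(C)C(C)(C)C)[C@H]21 | intermediate
9 | rings A and B complete ((Z)-3-butylidene-4,5,6,7-tetrahydrophthalide), bicyclic part with C6′ silyl enol ether and 3a′-silyloxy | CCC/C=C1\OC(=O)C2=C1CC[C@@H]1[C@H]3C[C@H](O[Si](C)(C)C(C)(C)C)[C@H](C=C3O[Si](C)(C)C(C)(C)C)[C@H]21 | intermediate
10 | C6′ ketone of 9 (3a′-silyloxy kept) | CCC/C=C1\OC(=O)C2=C1CC[C@@H]1[C@H]3C[C@H](O[Si](C)(C)C(C)(C)C)[C@H](CC3=O)[C@H]21 | intermediate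
11 | C6′ alcohol, hydroxyl syn to the C6–C7 bridge (6′R), 3a′-tert-butyldimethylsilyloxy | CCC/C=C1\OC(=O)C2=C1CC[C@@H]1[C@H]3C[C@H](O[Si](C)(C)C(C)(C)C)[C@H](C[C@H]3O)[C@H]21 | intermediate
12 | C6′ triisopropylsilyl ether of 11 | CCC/C=C1\OC(=O)C2=C1CC[C@@H]1[C@H]3C[C@H](O[Si](C)(C)C(C)(C)C)[C@H](C[C@H]3O[Si](C(C)C)(C(C)C)C(C)C)[C@H]21 | intermediate
13 | C3a′ alcohol (hydroxyl anti to the C6–C7 bridge), 6′-triisopropylsilyloxy | CCC/C=C1\OC(=O)C2=C1CC[C@@H]1[C@H]3C[C@H](O)[C@H](C[C@H]3O[Si](C(C)C)(C(C)C)C(C)C)[C@H]21 | intermediate
14 | C3a′ ketone, 6′-triisopropylsilyloxy | CCC/C=C1\OC(=O)C2=C1CC[C@@H]1[C@H]3CC(=O)[C@H](C[C@H]3O[Si](C(C)C)(C(C)C)C(C)C)[C@H]21 | intermediate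
15 | β-bromo enal: C3a′=C7a′ alkene with Br on C3a′ and CHO on C7a′ | CCC/C=C1\OC(=O)C2=C1CC[C@@H]1[C@H]3C(C=O)=C(Br)[C@H](C[C@H]3O[Si](C(C)C)(C(C)C)C(C)C)[C@H]21 | intermediate
16 | β-bromo acrylic acid: Br on C3a′, CO2H on C7a′ | CCC/C=C1\OC(=O)C2=C1CC[C@@H]1[C@H]3C(C(=O)O)=C(Br)[C@H](C[C@H]3O[Si](C(C)C)(C(C)C)C(C)C)[C@H]21 | intermediate
17 | (E)-pent-1-en-1-ylboronic acid | CCC/C=C/B(O)O | starting material
18 | (E)-pent-1-en-1-yl ester of 16 | CCC/C=C1\OC(=O)C2=C1CC[C@@H]1[C@H]3C(C(=O)O/C=C/CCC)=C(Br)[C@H](C[C@H]3O[Si](C(C)C)(C(C)C)C(C)C)[C@H]21 | intermediate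
19 | 6′-O-triisopropylsilyl ether of the target (rings A to D complete, both butylidenes Z) | CCC/C=C1\OC(=O)C2=C1CC[C@@H]1[C@H]3C4=C(/C(=C/CCC)OC4=O)[C@H](C[C@H]3O[Si](C(C)C)(C(C)C)C(C)C)[C@H]21 | intermediate
20 | CNP0289078.2, (3Z,3′Z,6S,7R,4′R,6′R,7′S)-6′-hydroxy bis(butylidene) phthalide dimer linked C6–C7′ and C7–C4′ | CCC/C=C1\OC(=O)C2=C1CC[C@@H]1[C@H]3C4=C(/C(=C/CCC)OC4=O)[C@H](C[C@H]3O)[C@H]21 | target

Total step count: 13. Longest linear sequence: 13 steps (from 1).

Steps most likely to fail

Step 12 (key step). After the 5-exo insertion the alkylpalladium intermediate may expel the ring oxygen by β-acyloxy elimination (ring opening) instead of β-hydride elimination, 6-endo insertion may compete, and the ester has to reach its less populated s-cis conformer before cyclising. The fallback sets out from acid 16: Sonogashira coupling with pent-1-yne (PdCl2(PPh3)2, CuI, Et3N, MeCN, room temperature to 50 °C) would give the 3a′-(pent-1-ynyl) acid F1. This should cyclise in the same flask by 5-exo-dig anti addition of the carboxylate across the alkyne to the (Z)-butylidene lactone, coming back to the route at 19. This alternative closes ring D through O2′–C3′ and is well-established chemistry for (Z)-β-halo acrylic acids.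

Step 1. 1,2-Addition of the dienolate to the enone, incomplete closure of the second Michael addition, or proton transfer between the final enolate and the ring B ketone before silylation would erode yield and the regiochemical purity of the enol ether. The fallback sets out from 1: silylation (t-BuMe2SiOTf, Et3N, CH2Cl2, 0 °C) would give (S)-2,5-bis(tert-butyldimethylsilyloxy)cyclohexa-1,3-diene F2, and a concerted endo Diels–Alder reaction of F2 with 2 under high pressure (about 1.2 GPa, CH2Cl2, room temperature) should deliver the same silyl enol ether, coming back at 5.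

Step 9. The hot, HBr-releasing Vilsmeier medium may add HBr across or isomerise the ring A enol lactone, or erode the silyl ether, before bromoformylation is complete. The fallback sets out from 14: condensation with tert-butoxybis(dimethylamino)methane (toluene, 80 °C) would give the (E)-7a′-(dimethylaminomethylene) ketone F3 under neutral conditions. Brief treatment of F3 with oxalyl bromide (CH2Cl2, −20 °C), then aqueous NaHCO3 to hydrolyse the bromo-iminium salt, should give the β-bromo enal, coming back at 15.

Further compounds
F1 | step 12 | 3a′-(pent-1-ynyl) C3a′=C7a′-ene-7a′-carboxylic acid (6′-triisopropylsilyloxy, rings A and B as in 16) | CCC/C=C1\OC(=O)C2=C1CC[C@@H]1[C@H]3C(C(=O)O)=C(C#CCCC)[C@H](C[C@H]3O[Si](C(C)C)(C(C)C)C(C)C)[C@H]21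
F2 | step 1 | (S)-2,5-bis(tert-butyldimethylsilyloxy)cyclohexa-1,3-diene | CC(C)(C)[Si](C)(C)OC1=CC[C@H](O[Si](C)(C)C(C)(C)C)C=C1
F3 | step 9 | (E)-7a′-(dimethylaminomethylene) C3a′ ketone (enaminone of 14) | CCC/C=C1\OC(=O)C2=C1CC[C@@H]1[C@H]3/C(=C\N(C)C)C(=O)[C@H](C[C@H]3O[Si](C(C)C)(C(C)C)C(C)C)[C@H]21
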